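The route rests on cutting the ten-membered carbocycle (C1–C10) at C1–C2. The furanone carbons C1–C2–C3 are treated as a masked ynone, so the key step, a chromium-mediated addition of a C2 iodoalkyne to the C1 aldehyde, forms that bond and closes the carbocycle as a cis-enyne in one operation, the Z C4=C5 alkene bringing the chain ends together. Oxidation and addition of the C10 oxygen to C3 then build the furanone ring. The cyclisation precursor is an open-chain iodoalkyne aldehyde that already carries the trans-disubstituted α-methylene γ-lactone (C7, C8, C11–C13), the quaternary C10 as its triethylsilyl ether and C6 as its tert-butyldimethylsilyl ether.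

Key step: step 20

Remark: atoms are numbered C1 (furanone carbonyl), C2 (furanone CH), C3 (O-bearing furanone carbon), C4 (methyl C15), C5, C6 (acyloxy carbon), C7, C8 (lactone O-carbon), C9, C10 (methyl C14), C11 (methylene C13), C12 (lactone carbonyl); the C1 carbinol of 34 and C11 of 27 are assumed to form as epimer mixtures, which is harmless because both centres are removed later.

Step 1
Reactants: 1 (S)-2-methylglycidol
Product: 2 (R)-2-methylpent-4-ene-1,2-diol
Conditions: CH2=CHMgBr (2.5 equiv), CuI (10 mol%), THF, −30 → 0 °C; aq. NH4Cl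
Reagents that add atoms: vinylmagnesium bromide, C=C[Mg]Br
Why: Copper-catalysed Grignard opening of the epoxide (SN2) should take place at the unsubstituted ring CH2, the future C9, so that no bond to the C10 stereocentre is broken and its configuration comes unchanged from 1.

Step 2
Reactants: 2 (R)-2-methylpent-4-ene-1,2-diol
Product: 3 (R)-1-[(4-methoxybenzyl)oxy]-2-methylpent-4-en-2-ol
Conditions: NaH (1.05 equiv), THF/DMF, 0 °C; 4-MeOC6H4CH2Cl, Bu4NI (cat.), 0 °C → rt
Reagents that add atoms: 4-methoxybenzyl chloride, COc1ccc(CCl)cc1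
Why: Williamson etherification, in which the primary alkoxide forms and is alkylated far faster than the hindered tertiary one, should protect C1–OH selectively.

Step 3
Reactants: 3 (R)-1-[(4-methoxybenzyl)oxy]-2-methylpent-4-en-2-ol
Product: 4 (R)-triethyl({1-[(4-methoxybenzyl)oxy]-2-methylpent-4-en-2-yl}oxy)silane
Conditions: Et3SiOTf, 2,6-lutidine, CH2Cl2, −78 → 0 °C
Reagents that add atoms: triethylsilyl trifluoromethanesulfonate, CC[Si](CC)(CC)OS(=O)(=O)C(F)(F)F
Why: Silyl ether formation at the hindered tertiary C10 hydroxyl calls for the silyl triflate with 2,6-lutidine and touches no stereocentre.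

Step 4
Reactants: 4 (R)-triethyl({1-[(4-methoxybenzyl)oxy]-2-methylpent-4-en-2-yl}oxy)silane
Product: 6 (R)-4-[(4-methoxybenzyl)oxy]-3-methyl-3-[(triethylsilyl)oxy]butanal, via ozonide 5 (not isolated)
Conditions: O3, CH2Cl2, −78 °C (Sudan Red 7B end-point); then PPh3, −78 °C → rt
Reagents that add atoms: ozone, [O-][O+]=O
Why: Ozonolysis of the terminal alkene with reductive work-up (PPh3) should unmask the C8 aldehyde, the indicator end-point preventing over-oxidation of the anisyl ring.

Step 5
Reactants: 7 (R)-4-benzyloxazolidin-2-one; 8 methyl 4-chloro-4-oxobutanoate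
Product: 9 methyl (R)-4-(4-benzyl-2-oxooxazolidin-3-yl)-4-oxobutanoate
Conditions: n-BuLi, THF, −78 °C; then 8, −78 → 0 °C
Reagents that add atoms: none
Why: N-Acylation of the lithiated Evans oxazolidinone by the acid chloride should give the imide, the ester end being far less electrophilic.

Step 6
Reactants: 10 prop-2-yn-1-ol
Product: 12 (Z)-3-iodo-2-methylprop-2-en-1-ol, via alkenylmagnesium alkoxide 11 (not isolated)
Conditions: MeMgBr (2.5 equiv), CuI (10 mol%), THF, −10 °C → rt; then I2, −78 → 0 °C; aq. NH4Cl
Reagents that add atoms: methylmagnesium bromide, C[Mg]Br; iodine, II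
Why: Copper-catalysed anti-carbomagnesiation of the propargylic alkoxide puts the methyl on the internal carbon and magnesium on the terminal carbon cis to the CH2O group, and iodinolysis with retention should fix the Z vinyl iodide that later becomes the C4=C5 alkene.

Step 7
Reactants: 12 (Z)-3-iodo-2-methylprop-2-en-1-ol
Product: 13 (Z)-3-iodo-2-methylprop-2-enal
Conditions: MnO2 (activated, excess), CH2Cl2, rt; carried on as a solution
Reagents that add atoms: none
Why: Oxidation of the allylic alcohol with MnO2 is chemoselective and should leave the vinyl iodide and the alkene geometry untouched.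

Step 8
Reactants: 13 (Z)-3-iodo-2-methylprop-2-enal
Product: 14 (Z)-1-iodo-2-methylbut-1-en-3-yne
Conditions: Me3SiCHN2, n-BuLi, THF, −78 °C; then 13, −78 → 0 °C
Reagents that add atoms: (trimethylsilyl)diazomethane, C[Si](C)(C)C=[N+]=[N-]
Why: Colvin homologation: lithiated trimethylsilyldiazomethane adds to the aldehyde and, after Peterson elimination and loss of N2, the alkylidene carbene rearranges by 1,2-hydrogen shift to the terminal alkyne, avoiding the methoxide conditions under which enals fail.

Step 9
Reactants: 14 (Z)-1-iodo-2-methylbut-1-en-3-yne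
Product: 15 (Z)-(4-iodo-3-methylbut-3-en-1-yn-1-yl)trimethylsilane
Conditions: LiN(SiMe3)2, THF, −78 °C; Me3SiCl, −78 → 0 °C
Reagents that add atoms: chlorotrimethylsilane, C[Si](C)(C)Cl
Why: C-Silylation of the lithium acetylide should protect the alkyne, LiN(SiMe3)2 being basic enough for the alkyne C–H but not for the vinylic C–H next to iodine.

Step 10
Reactants: 9 methyl (R)-4-(4-benzyl-2-oxooxazolidin-3-yl)-4-oxobutanoate; 6 (R)-4-[(4-methoxybenzyl)oxy]-3-methyl-3-[(triethylsilyl)oxy]butanal
Product: 18 trans-lactone imide, via boron enolate 16 (not isolated), via aldol hydroxy ester 17 (not isolated)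
Conditions: 9, Bu2BOTf, i-Pr2NEt, CH2Cl2, −78 → 0 °C; 6, −78 → 0 °C; pH 7 phosphate buffer, MeOH, H2O2; then PPTS (cat.), CH2Cl2, rt
Reagents that add atoms: none
Why: Evans syn-aldol reaction: the Z boron enolate 16 should add to 6 through a Zimmerman–Traxler chair on the enolate face away from the benzyl group, which sets C7 (R) and C8 (S) under auxiliary control, and acid-catalysed lactonisation of the C8 hydroxyl onto the methyl ester then closes the γ-lactone, placing C6 and C9 trans.

Step 11
Reactants: 18 trans-lactone imide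
Product: 20 trans-lactone acid, via peroxy acid 19 (not isolated)
Conditions: LiOH, H2O2, THF/H2O, 0 °C; Na2SO3; then 1 M HCl to pH 3
Reagents that add atoms: hydrogen peroxide, OO
Why: Hydroperoxide cleavage of the Evans imide should attack the exocyclic carbonyl selectively, and acidification closes again any lactone opened by hydroxide, so C7 and C8 stay as set.

Step 12
Reactants: 20 trans-lactone acid; 15 (Z)-(4-iodo-3-methylbut-3-en-1-yn-1-yl)trimethylsilane
Product: 24 Z-enone lactone, via acid chloride 21 (not isolated), via alkenyllithium 22 (not isolated), via alkenylzinc chloride 23 (not isolated)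
Conditions: 20, 1-chloro-N,N,2-trimethylprop-1-en-1-amine, CH2Cl2, 0 °C → rt; separately 15, t-BuLi (2 equiv), Et2O, −78 °C, then ZnCl2, THF, −78 → 0 °C; combine, Pd(PPh3)4 (5 mol%), THF, 0 °C → rt
Reagents that add atoms: none
Why: Negishi acylation: the acid chloride made under neutral conditions should couple with the Z alkenylzinc reagent under zerovalent palladium catalysis with retention of alkene geometry, organozinc reagents leaving the lactone untouched.

Step 13
Reactants: 24 Z-enone lactone
Product: 25 (6S)-allylic alcohol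
Conditions: LiBH(s-Bu)3, THF, −78 °C; AcOH quench at −78 °C
Reagents that add atoms: none
Why: Felkin–Anh controlled 1,2-reduction: the bulky hydride should attack the C6 ketone anti to the C7–C8 bond and past H7 to give the (6S) alcohol, the fully substituted β-carbon C4 disfavouring conjugate reduction and the low temperature sparing the lactone.

Step 14
Reactants: 25 (6S)-allylic alcohol
Product: 26 C6 tert-butyldimethylsilyl ether
Conditions: t-BuMe2SiOTf, 2,6-lutidine, CH2Cl2, −78 → 0 °C
Reagents that add atoms: tert-butyldimethylsilyl trifluoromethanesulfonate, CC(C)(C)[Si](C)(C)OS(=O)(=O)C(F)(F)F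
Why: Silyl ether formation with the silyl triflate and 2,6-lutidine should cap the hindered allylic C6 hydroxyl, which must stay protected so that O6 can never add to the neighbouring alkyne.

Step 15
Reactants: 26 C6 tert-butyldimethylsilyl ether
Product: 27 α-(dimethylaminomethyl) lactone
Conditions: LiN(i-Pr)2, THF, −78 °C; CH2=NMe2+ I−, −78 → 0 °C
Reagents that add atoms: N,N-dimethylmethyleneiminium iodide, C=[N+](C)C.[I-]
Why: Mannich reaction of the lithium lactone enolate with Eschenmoser's salt should install the aminomethyl group at C11, the new centre being of no consequence because it becomes sp2 in the next step.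

Step 16
Reactants: 27 α-(dimethylaminomethyl) lactone
Product: 29 α-methylene lactone, via ammonium iodide 28 (not isolated)
Conditions: MeI, CH2Cl2, rt; then aq. NaHCO3, rt
Reagents that add atoms: none
Why: N-Methylation to the quaternary ammonium salt followed by base-induced β-elimination of trimethylamine (Hofmann-type elimination) should give the exocyclic C11=C13 methylene.

Step 17
Reactants: 29 α-methylene lactone
Product: 30 C1 primary alcohol
Conditions: DDQ, CH2Cl2/pH 7 phosphate buffer, 0 °C
Reagents that add atoms: none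
Why: Oxidative cleavage of the 4-methoxybenzyl ether with DDQ in buffered medium should free C1–OH while silyl ethers, enyne and α-methylene lactone are not electron-rich enough to react.

Step 18
Reactants: 30 C1 primary alcohol
Product: 31 C1 aldehyde
Conditions: Dess–Martin periodinane, NaHCO3, CH2Cl2, 0 °C → rt
Reagents that add atoms: none
Why: Dess–Martin oxidation should give the C1 aldehyde, which has no α-hydrogen, so C10 cannot epimerise.

Step 19
Reactants: 31 C1 aldehyde
Product: 32 iodoalkyne aldehyde
Conditions: N-iodosuccinimide, AgNO3 (10 mol%), DMF, rt, dark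
Reagents that add atoms: N-iodosuccinimide, O=C1CCC(=O)N1I
Why: Silver-catalysed iododesilylation: AgNO3 converts the C-silyl alkyne into a silver acetylide that N-iodosuccinimide iodinates, giving the iodoalkyne directly and just before use.

Step 20
Reactants: 32 iodoalkyne aldehyde
Product: 34 ten-membered enynol, via alkynylchromium dichloride 33 (not isolated)
Conditions: CrCl2 (8 equiv), NiCl2 (1 mol%), THF (degassed), rt, slow addition of 32 to a final concentration of about 2 mM; aqueous work-up
Reagents that add atoms: none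
Why: Two equivalents of divalent chromium reduce the C–I bond of the iodoalkyne (a trace of NiCl2 assisting) to the alkynyl species 33 of trivalent chromium, whose carbon C2 then adds to the chromium-bound C1 aldehyde. The closest known reaction is the intramolecular Nozaki–Hiyama–Kishi alkynylation of aldehydes by iodoalkynes, which is used to close ten-membered enyne and enediyne carbocycles. Ring formation is a 10-exo-trig closure of the C1–C10 carbocycle; the Z-configured C4=C5 bond holds both chain ends on one side and the sp-hybridised C2 and C3 carry no hydrogens that could clash across the ring. The new C1 carbinol centre is not controlled and need not be, because step 21 oxidises it. The step needs chemoselectivity for the aldehyde over the α-methylene lactone and the silyl ethers, which the weakly basic and oxophilic organochromium reagent provides, and ring closure over intermolecular coupling, which slow addition at high dilution secures; C1 has no α-hydrogen, so neither enolisation nor epimerisation at C10 can compete.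

Step 21
Reactants: 34 ten-membered enynol
Product: 35 ten-membered ynone
Conditions: Dess–Martin periodinane, NaHCO3, CH2Cl2, 0 °C
Reagents that add atoms: none
Why: Dess–Martin oxidation of the propargylic alcohol should give the ynone and erases the uncontrolled C1 centre.

Step 22
Reactants: 35 ten-membered ynone
Product: 37 furanone C6 silyl ether, via hydroxy ynone 36 (not isolated)
Conditions: HF·pyridine, pyridine, THF, 0 °C; then Ph3PAuCl (5 mol%), AgOTf (5 mol%), CH2Cl2, rt
Reagents that add atoms: none
Why: Buffered HF·pyridine should cleave the triethylsilyl ether much faster than the bulkier tert-butyldimethylsilyl ether, and the freed C10 hydroxyl then adds to C3 of the ynone in a 5-endo-dig cycloisomerisation (oxa-Michael type, catalysed by monovalent gold) to give the 3(2H)-furanone while O6 is still blocked.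

Step 23
Reactants: 37 furanone C6 silyl ether
Product: 38 furanone C6 alcohol
Conditions: HF·pyridine (excess), THF, 0 °C → rt
Reagents that add atoms: none
Why: Fluoride-mediated desilylation under mildly acidic conditions should free the C6 hydroxyl without base-induced acyl migration or attack on the α-methylene lactone.

Step 24
Reactants: 39 methyl angelate
Product: 40 (Z)-2-methylbut-2-en-1-ol
Conditions: i-Bu2AlH (2.2 equiv), CH2Cl2, −78 °C; aq. potassium sodium tartrate
Reagents that add atoms: none
Why: 1,2-Reduction of the ester with i-Bu2AlH should give the allylic alcohol without touching the Z alkene.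

Step 25
Reactants: 40 (Z)-2-methylbut-2-en-1-ol
Product: 41 [(2S,3R)-2,3-dimethyloxiran-2-yl]methanol
Conditions: Ti(Oi-Pr)4 (10 mol%), L-(+)-diethyl tartrate (12 mol%), t-BuOOH, 4 Å molecular sieves, CH2Cl2, −20 °C
Reagents that add atoms: tert-butyl hydroperoxide, CC(C)(C)OO
Why: Sharpless asymmetric epoxidation: with L-(+)-diethyl tartrate the titanium complex should deliver oxygen to the alkene face that gives the (2S,3R) epoxy alcohol, syn addition keeping the two methyl groups trans.

Step 26
Reactants: 41 [(2S,3R)-2,3-dimethyloxiran-2-yl]methanol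
Product: 42 (2R,3R)-2,3-dimethyloxirane-2-carboxylic acid
Conditions: TEMPO (cat.), PhI(OAc)2 (2.2 equiv), MeCN/H2O, rt
Reagents that add atoms: water, O
Why: TEMPO-catalysed oxidation with PhI(OAc)2 in aqueous acetonitrile should take the primary alcohol through the aldehyde hydrate to the acid under near-neutral conditions that spare the epoxide, the change of the C2 descriptor to R being a matter of priorities only.

Step 27
Reactants: 42 (2R,3R)-2,3-dimethyloxirane-2-carboxylic acid; 38 furanone C6 alcohol
Product: 44 target CNP0258430.3, via mixed anhydride 43 (not isolated)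
Conditions: 42, 2,4,6-Cl3C6H2COCl, Et3N, THF, rt; then 38, DMAP, toluene, rt
Reagents that add atoms: none
Why: Yamaguchi esterification: the mixed anhydride 43 should transfer the hindered acyl group to the C6 hydroxyl through the acylpyridinium ion formed with DMAP, no stereocentre of acid or alcohol being involved.

Compound list
1 | (S)-2-methylglycidol, (S)-(2-methyloxiran-2-yl)methanol | OC[C@@]1(C)CO1 | starting material
2 | (R)-2-methylpent-4-ene-1,2-diol | C=CC[C@@](C)(O)CO | intermediate
3 | (R)-1-[(4-methoxybenzyl)oxy]-2-methylpent-4-en-2-ol | C=CC[C@@](C)(O)COCc1ccc(OC)cc1 | intermediate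
4 | (R)-triethyl({1-[(4-methoxybenzyl)oxy]-2-methylpent-4-en-2-yl}oxy)silane | C=CC[C@@](C)(O[Si](CC)(CC)CC)COCc1ccc(OC)cc1 | intermediate
5 | ozonide of 4 (1,2,4-trioxolane, both epimers at the ring carbon) | C1OC(C[C@@](C)(O[Si](CC)(CC)CC)COCc2ccc(OC)cc2)OO1 | intermediate (not isolated)
6 | (R)-4-[(4-methoxybenzyl)oxy]-3-methyl-3-[(triethylsilyl)oxy]butanal (C8 aldehyde with C9, C10, C1) | O=CC[C@@](C)(O[Si](CC)(CC)CC)COCc1ccc(OC)cc1 | intermediate
7 | (R)-4-benzyloxazolidin-2-one | O=C1N[C@H](Cc2ccccc2)CO1 | starting material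
8 | methyl 4-chloro-4-oxobutanoate | COC(=O)CCC(=O)Cl | starting material
9 | methyl (R)-4-(4-benzyl-2-oxooxazolidin-3-yl)-4-oxobutanoate | COC(=O)CCC(=O)N1[C@H](Cc2ccccc2)COC1=O | intermediate
10 | prop-2-yn-1-ol | C#CCO | starting material
11 | alkenylmagnesium alkoxide, bromomagnesium (Z)-3-(bromomagnesio)-2-methylprop-2-en-1-olate | Br[Mg]OC/C(C)=C\[Mg]Br | intermediate (not isolated)
12 | (Z)-3-iodo-2-methylprop-2-en-1-ol | OC/C(C)=C\I | intermediate
13 | (Z)-3-iodo-2-methylprop-2-enal | O=C/C(C)=C\I | intermediate
14 | (Z)-1-iodo-2-methylbut-1-en-3-yne | C#C/C(C)=C\I | intermediate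
15 | (Z)-(4-iodo-3-methylbut-3-en-1-yn-1-yl)trimethylsilane | C[Si](C)(C)C#C/C(C)=C\I | intermediate
16 | boron enolate, Z dibutylboron enolate of 9 | CCCCB(CCCC)O/C(=C\CC(=O)OC)N1[C@H](Cc2ccccc2)COC1=O | intermediate (not isolated)
17 | aldol hydroxy ester, syn adduct with C7 (R) and C8 (S) | COC(=O)C[C@H]([C@@H](O)C[C@@](C)(O[Si](CC)(CC)CC)COCc1ccc(OC)cc1)C(=O)N1[C@H](Cc2ccccc2)COC1=O | intermediate (not isolated)
18 | trans-lactone imide, (R)-4-benzyl-3-{[(2S,3R)-2-{(R)-3-[(4-methoxybenzyl)oxy]-2-methyl-2-[(triethylsilyl)oxy]propyl}-5-oxotetrahydrofuran-3-yl]carbonyl}oxazolidin-2-one | O=C([C@@H]1CC(=O)O[C@H]1C[C@@](C)(O[Si](CC)(CC)CC)COCc1ccc(OC)cc1)N1[C@H](Cc2ccccc2)COC1=O | intermediate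
19 | peroxy acid of 20 | OOC(=O)[C@@H]1CC(=O)O[C@H]1C[C@@](C)(O[Si](CC)(CC)CC)COCc1ccc(OC)cc1 | intermediate (not isolated)
20 | trans-lactone acid, (2S,3R)-2-{(R)-3-[(4-methoxybenzyl)oxy]-2-methyl-2-[(triethylsilyl)oxy]propyl}-5-oxotetrahydrofuran-3-carboxylic acid | OC(=O)[C@@H]1CC(=O)O[C@H]1C[C@@](C)(O[Si](CC)(CC)CC)COCc1ccc(OC)cc1 | intermediate
21 | acid chloride of 20 | ClC(=O)[C@@H]1CC(=O)O[C@H]1C[C@@](C)(O[Si](CC)(CC)CC)COCc1ccc(OC)cc1 | intermediate (not isolated)
22 | alkenyllithium, (Z)-[2-methyl-4-(trimethylsilyl)but-1-en-3-yn-1-yl]lithium | C[Si](C)(C)C#C/C(C)=C\[Li] | intermediate (not isolated)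
23 | alkenylzinc chloride, (Z)-[2-methyl-4-(trimethylsilyl)but-1-en-3-yn-1-yl]zinc chloride | C[Si](C)(C)C#C/C(C)=C\[Zn]Cl | intermediate (not isolated)
24 | Z-enone lactone, (4R,5S)-5-{(R)-3-[(4-methoxybenzyl)oxy]-2-methyl-2-[(triethylsilyl)oxy]propyl}-4-[(Z)-3-methyl-5-(trimethylsilyl)pent-2-en-4-ynoyl]dihydrofuran-2(3H)-one | C[Si](C)(C)C#C/C(C)=C\C(=O)[C@@H]1CC(=O)O[C@H]1C[C@@](C)(O[Si](CC)(CC)CC)COCc1ccc(OC)cc1 | intermediate
25 | (6S)-allylic alcohol, 24 with the C6 ketone reduced to the (S) carbinol | C[Si](C)(C)C#C/C(C)=C\[C@H](O)[C@@H]1CC(=O)O[C@H]1C[C@@](C)(O[Si](CC)(CC)CC)COCc1ccc(OC)cc1 | intermediate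
26 | C6 tert-butyldimethylsilyl ether of 25 | C[Si](C)(C)C#C/C(C)=C\[C@H](O[Si](C)(C)C(C)(C)C)[C@@H]1CC(=O)O[C@H]1C[C@@](C)(O[Si](CC)(CC)CC)COCc1ccc(OC)cc1 | intermediate
27 | α-(dimethylaminomethyl) lactone, 26 with CH2NMe2 at C11 (both C11 epimers) | C[Si](C)(C)C#C/C(C)=C\[C@H](O[Si](C)(C)C(C)(C)C)[C@@H]1C(CN(C)C)C(=O)O[C@H]1C[C@@](C)(O[Si](CC)(CC)CC)COCc1ccc(OC)cc1 | intermediate
28 | ammonium iodide, N-methylated 27 | C[Si](C)(C)C#C/C(C)=C\[C@H](O[Si](C)(C)C(C)(C)C)[C@@H]1C(C[N+](C)(C)C)C(=O)O[C@H]1C[C@@](C)(O[Si](CC)(CC)CC)COCc1ccc(OC)cc1.[I-] | intermediate (not isolated)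
29 | α-methylene lactone, C1 4-methoxybenzyl ether, C-silyl alkyne | C[Si](C)(C)C#C/C(C)=C\[C@H](O[Si](C)(C)C(C)(C)C)[C@@H]1C(=C)C(=O)O[C@H]1C[C@@](C)(O[Si](CC)(CC)CC)COCc1ccc(OC)cc1 | intermediate
30 | C1 primary alcohol | C[Si](C)(C)C#C/C(C)=C\[C@H](O[Si](C)(C)C(C)(C)C)[C@@H]1C(=C)C(=O)O[C@H]1C[C@@](C)(O[Si](CC)(CC)CC)CO | intermediate
31 | C1 aldehyde with C-silyl alkyne | C[Si](C)(C)C#C/C(C)=C\[C@H](O[Si](C)(C)C(C)(C)C)[C@@H]1C(=C)C(=O)O[C@H]1C[C@@](C)(O[Si](CC)(CC)CC)C=O | intermediate
32 | iodoalkyne aldehyde (precursor of the key step): Z-enyne, trans α-methylene lactone, C6 tert-butyldimethylsilyl ether, C10 triethylsilyl ether | IC#C/C(C)=C\[C@H](O[Si](C)(C)C(C)(C)C)[C@@H]1C(=C)C(=O)O[C@H]1C[C@@](C)(O[Si](CC)(CC)CC)C=O | intermediate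
33 | alkynylchromium dichloride from 32 | Cl[Cr](Cl)C#C/C(C)=C\[C@H](O[Si](C)(C)C(C)(C)C)[C@@H]1C(=C)C(=O)O[C@H]1C[C@@](C)(O[Si](CC)(CC)CC)C=O | intermediate (not isolated)
34 | ten-membered enynol fused to the lactone (product of the key step, both C1 epimers) | OC1C#C/C(C)=C\[C@H](O[Si](C)(C)C(C)(C)C)[C@@H]2C(=C)C(=O)O[C@H]2C[C@@]1(C)O[Si](CC)(CC)CC | intermediate
35 | ten-membered ynone | O=C1C#C/C(C)=C\[C@H](O[Si](C)(C)C(C)(C)C)[C@@H]2C(=C)C(=O)O[C@H]2C[C@@]1(C)O[Si](CC)(CC)CC | intermediate
36 | hydroxy ynone with free C10 hydroxyl | O=C1C#C/C(C)=C\[C@H](O[Si](C)(C)C(C)(C)C)[C@@H]2C(=C)C(=O)O[C@H]2C[C@@]1(C)O | intermediate (not isolated)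
37 | furanone C6 silyl ether (full ring system, C6 tert-butyldimethylsilyl ether) | C=C1C(=O)O[C@H]2C[C@@]3(C)OC(=CC3=O)/C(C)=C\[C@H](O[Si](C)(C)C(C)(C)C)[C@H]12 | intermediate
38 | furanone C6 alcohol | C=C1C(=O)O[C@H]2C[C@@]3(C)OC(=CC3=O)/C(C)=C\[C@H](O)[C@H]12 | intermediate
39 | methyl angelate, methyl (Z)-2-methylbut-2-enoate | C/C=C(/C)C(=O)OC | starting material
40 | (Z)-2-methylbut-2-en-1-ol | C/C=C(/C)CO | intermediate
41 | [(2S,3R)-2,3-dimethyloxiran-2-yl]methanol | OC[C@]1(C)O[C@@H]1C | intermediate
42 | (2R,3R)-2,3-dimethyloxirane-2-carboxylic acid (epoxyangelic acid) | OC(=O)[C@]1(C)O[C@@H]1C | intermediate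
43 | mixed anhydride of 42 with 2,4,6-trichlorobenzoic acid | O=C(OC(=O)[C@]1(C)O[C@@H]1C)c1c(Cl)cc(Cl)cc1Cl | intermediate (not isolated)
44 | CNP0258430.3 | C=C1C(=O)O[C@H]2C[C@@]3(C)OC(=CC3=O)/C(C)=C\[C@H](OC(=O)[C@]3(C)O[C@@H]3C)[C@H]12 | target

Total step count: 27. Longest linear sequence: 19 steps (steps 1–4, 10–23 and 27, from (S)-2-methylglycidol).

Steps most likely to fail

Step 20. Intermolecular coupling to dimers and oligomers, or simple reduction of the C–I bond, may outrun closure of the ten-membered ring. The fallback sets out from aldehyde 31: the C-silyl group would be removed with AgNO3 (10 mol%) in MeOH/H2O/CH2Cl2 to give the terminal alkyne aldehyde F1. Slow addition of F1 to LiN(SiMe3)2 and CeCl3 in THF at −78 °C under high dilution (intramolecular acetylide addition to the non-enolisable aldehyde, as used for enediyne carbocycles) should return to the route at enynol 34.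

Step 13. Hydride delivery to the C6 ketone may show poor facial selectivity, so that much of the material ends as the C6 epimer. The fallback sets out from enone 24: the separated (6R) alcohol F2 would be inverted by a Mitsunobu reaction (ClCH2CO2H, PPh3, DIAD, toluene, 0 °C) to the (6S) chloroacetate F3. Cleavage of F3 with thiourea and NaHCO3 in EtOH, which leaves the lactone alone, should return to the route at alcohol 25.

Step 22. The C6 silyl ether may be lost together with the C10 one, or the 5-endo-dig closure may be slow, so that O6 adds to C3 and a furan forms at the expense of the C6 stereocentre. The fallback sets out from ynone 35: conjugate addition of Et2NH (1 equiv, THF, −20 °C) would mask C3 as the β-(diethylamino)enone F4. HF·pyridine/pyridine followed by aqueous AcOH should then free the C10 hydroxyl and close the ring by addition–elimination with loss of diethylamine, coming back to the route at furanone 37.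

Further compounds
F1 | step 20 | terminal alkyne aldehyde (31 without the C-silyl group) | C#C/C(C)=C\[C@H](O[Si](C)(C)C(C)(C)C)[C@@H]1C(=C)C(=O)O[C@H]1C[C@@](C)(O[Si](CC)(CC)CC)C=O
F2 | step 13 | (6R) alcohol, C6 epimer of 25 | C[Si](C)(C)C#C/C(C)=C\[C@@H](O)[C@@H]1CC(=O)O[C@H]1C[C@@](C)(O[Si](CC)(CC)CC)COCc1ccc(OC)cc1
F3 | step 13 | (6S) chloroacetate of 25 | C[Si](C)(C)C#C/C(C)=C\[C@H](OC(=O)CCl)[C@@H]1CC(=O)O[C@H]1C[C@@](C)(O[Si](CC)(CC)CC)COCc1ccc(OC)cc1
F4 | step 22 | β-(diethylamino)enone from 35 (C2=C3 geometry open) | O=C1C=C(N(CC)CC)/C(C)=C\[C@H](O[Si](C)(C)C(C)(C)C)[C@@H]2C(=C)C(=O)O[C@H]2C[C@@]1(C)O[Si](CC)(CC)CC
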